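**Plan**

1. Cuts: the 2H-pyran is opened at C2 (C–H from hydride; C–O and C–C back to a dihydropyranone built from (E)-dodec-4-en-3-one). The cyclopentane is cut at the bond between the CH2 beside its carbinol and the ring-fusion CH. The bicyclo[2.2.2] lactone is cut by retro-[4+2] into a 3-benzyloxy-2-pyrone-4-carboxylate and benzyl vinyl ether. The pyrone is cut into an alkoxyacetate, an oxalate and an alkyne from (S)-epibromohydrin.
2. Forward order: 2-pyrone, then the bridged lactone (inverse-demand Diels–Alder), then the cyclopentane (radical closure), then the dihydropyranone, then the 2H-pyran, then desilylation.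
3. Stereochemistry: the cyclopentane carbinol comes from (S)-epibromohydrin; both bridgeheads and the cage carbinol from the catalyst-controlled endo cycloaddition; the ring-fusion CH from the radical closure; the ester-bearing CH by equilibration; pyran C2 by hydride delivery anti to the lactone carbonyl.
4. Enabling feature: the C4=C5 bond of the pyrone, conjugated to the C4 ester, survives the cycloaddition as the enoate bridge of the 2-oxabicyclo[2.2.2]octenone. Its β-carbon is 1,5-related, through the side-chain bridgehead, to the CH2Br carbon.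

Key step: step 9

In step 8, whichever enantiomer of the bis(oxazoline) ligand (2,2'-(propane-2,2-diyl)bis(4-tert-butyl-4,5-dihydro-1,3-oxazole), "t-Bu-box") gives the absolute configuration drawn for 16 is taken; the sense of induction for this binding mode is unknown.

Locants: 2-pyrone numbering for 14. For 16 and later cage compounds, C1 = bridgehead carrying the side chain, O2, C3 = lactone carbonyl, C4 = oxygenated bridgehead, C5/C6 = enoate bridge (C5 next to C4), C7/C8 = third bridge (C8 next to C4). "Pyran C2" is the carbon bearing the nonenyl chain.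

**Step 1**
Reactants: 1 octanal; 2 diethyl (2-oxobutyl)phosphonate
Product: 3 (E)-dodec-4-en-3-one
Conditions: NaH, THF, 0 °C to rt
Reagents that add atoms: none
Why: Horner–Wadsworth–Emmons olefination of the aldehyde with the stabilised β-keto phosphonate anion should give the E-enone, the phosphonate carbon being the only nucleophilic site.

**Step 2**
Reactants: 4 (S)-epibromohydrin; 5 acetylene
Product: 6 (S)-1-bromopent-4-yn-2-ol
Conditions: 5, n-BuLi, THF, −78 °C; BF3·OEt2; 4, −78 °C; NH4Cl (aq) quench at −78 °C
Reagents that add atoms: none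
Why: BF3-promoted epoxide opening by lithium acetylide (Yamaguchi–Hirao alkynylation) at the unsubstituted epoxide carbon leaves the stereocentre untouched, so the (S) carbinol that becomes the cyclopentanol carbon is taken from the chiral pool, and the cold quench keeps the bromohydrin from closing back to an epoxide.

**Step 3**
Reactants: 6 (S)-1-bromopent-4-yn-2-ol
Product: 7 tert-butyl{[(2S)-1-bromopent-4-yn-2-yl]oxy}diphenylsilane
Conditions: TBDPSCl, imidazole, CH2Cl2, 0 °C to rt
Reagents that add atoms: tert-butyl(chloro)diphenylsilane, CC(C)(C)[Si](Cl)(c1ccccc1)c1ccccc1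
Why: Imidazole-mediated silylation of the secondary alcohol is too weakly basic to displace bromide, and the tert-butyldiphenylsilyl ether is chosen because it should survive the trifluoroacetic acid of step 7 and the hydrogenolysis of step 10.

**Step 4**
Reactants: 8 tert-butyl 2-(benzyloxy)acetate; 9 dibenzyl oxalate
Product: 10 1-benzyl 4-tert-butyl 3-(benzyloxy)-2-oxobutanedioate
Conditions: LiN(SiMe3)2 (2 equiv), THF, −78 °C to 0 °C; HCl (aq)
Reagents that add atoms: none
Why: Crossed Claisen condensation, in which the lithium enolate of the α-alkoxy ester acylates the non-enolisable oxalate once and the acidic product is held as its enolate until work-up.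

**Step 5**
Reactants: 10 1-benzyl 4-tert-butyl 3-(benzyloxy)-2-oxobutanedioate
Product: 11 1-benzyl 4-tert-butyl (2E)-3-(benzyloxy)-2-{[(trifluoromethyl)sulfonyl]oxy}but-2-enedioate
Conditions: NaH, Et2O, 0 °C; Tf2O, −78 °C to 0 °C
Reagents that add atoms: trifluoromethanesulfonic anhydride, O=S(=O)(OS(=O)(=O)C(F)(F)F)C(F)(F)F
Why: O-Sulfonylation of the sodium enolate, held in a six-membered chelate with the enolate oxygen cis to the tert-butyl ester, should give the E enol triflate in which the leaving group and the future lactone carboxyl are cis.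

**Step 6**
Reactants: 11 enol triflate; 7 tert-butyl{[(2S)-1-bromopent-4-yn-2-yl]oxy}diphenylsilane
Product: 12 1-benzyl 4-tert-butyl (2Z)-3-(benzyloxy)-2-[(4S)-5-bromo-4-(tert-butyldiphenylsilyloxy)pent-1-yn-1-yl]but-2-enedioate
Conditions: PdCl2(PPh3)2 (3 mol%), CuI (6 mol%), Et3N, THF, rt
Reagents that add atoms: none
Why: Sonogashira coupling of the electron-poor enol triflate with the terminal alkyne proceeds with retention of alkene geometry, and the primary bromide and silyl ether are inert to the palladium–copper system at room temperature.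

**Step 7**
Reactants: 12 enynoate diester
Product: 14 benzyl 3-(benzyloxy)-6-[(2S)-3-bromo-2-(tert-butyldiphenylsilyloxy)propyl]-2-oxo-2H-pyran-4-carboxylate, via enynoic acid 13 (not isolated)
Conditions: TFA, CH2Cl2, 0 °C to rt; evaporate; ZnBr2 (10 mol%), THF, rt
Reagents that add atoms: none
Why: Acidolysis removes only the tert-butyl ester, and the freed acid, cis to the alkyne, closes 6-endo-dig at the alkyne carbon remote from the diester alkene (ZnBr2-catalysed lactonisation of a (Z)-2-en-4-ynoic acid, a conjugate-addition-type closure) to give the 2-pyrone, not the 5-exo ylidene butenolide.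

**Step 8**
Reactants: 14 pyrone; 15 benzyl vinyl ether
Product: 16 benzyl 4,8-bis(benzyloxy)-1-[(2S)-3-bromo-2-(tert-butyldiphenylsilyloxy)propyl]-3-oxo-2-oxabicyclo[2.2.2]oct-5-ene-5-carboxylate (8-OBn syn to the C5=C6 bridge)
Conditions: Cu(OTf)2 (10 mol%), t-Bu-box (11 mol%, the enantiomer that leads to 16), 4 Å molecular sieves, CH2Cl2, −20 °C
Reagents that add atoms: none
Why: Inverse-electron-demand Diels–Alder reaction of the ester-activated 2-pyrone with an enol ether under chiral Lewis acid catalysis, a known reaction type for electron-poor 2-pyrones, in which two-point binding of the C3 benzyloxy oxygen and the lactone carbonyl to copper should fix the diene face, the nucleophilic CH2 terminus bonds to pyrone C6 as enol ethers do with 2-pyrones, and the endo transition state places the new C8 benzyloxy group syn to the enoate bridge, so both bridgeheads and C8 are set here.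

**Step 9**
Reactants: 16 bromo cycloadduct
Product: 18 cyclopentane-fused cage ester (ring C1–CH2–CH(OTBDPS)–CH2–C6; new C6–CH2 bond and C5 benzyl ester syn to the lactone bridge), via ester epimer mixture 17 (not isolated)
Conditions: (Me3Si)3SiH, Et3B, air, toluene, 0 °C to rt; then DBU, rt
Reagents that add atoms: none
Why: The (Me3Si)3Si radical abstracts bromine and the primary alkyl radical adds to C6, the β-carbon of the bridging enoate, after which the α-ester radical takes hydrogen from the silane; the closest known reaction type is the tin-free reductive radical conjugate (Giese-type) cyclisation of haloalkyl acrylates. The cyclopentane closes in the 5-exo-trig mode, since C6 is 1,5 to the radical carbon through bridgehead C1, and 6-endo attack at the ester-bearing C5 is slower and polarity-mismatched. The ring-fusion centre C6 is controlled by the cage: the alkene face syn to the lactone bridge is flanked only by the ring oxygen, the other face is screened by the C7 methylene and the endo C8 benzyloxy group, and the chair-like transition state with the silyloxy group pseudo-equatorial (1,3-trans outcome) selects the same face. The ester-bearing centre C5 is then set under thermodynamic control, DBU equilibrating the epimers to the one with the ester syn to the lactone bridge, remote from the C8 benzyloxy group. The step needs cyclisation to outrun direct reduction of the primary radical, which the activated acceptor and the slow hydrogen donor should secure, and carrying the ring carbinol as its silyl ether avoids the base-induced loss of the lactone oxygen that a ketone at that position would invite.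

**Step 10**
Reactants: 18 cyclopentane-fused cage ester
Product: 19 hydroxy acid (C5 carboxylic acid with free C4 and C8 hydroxyls)
Conditions: H2 (1 atm), Pd/C, EtOAc, rt
Reagents that add atoms: none
Why: Hydrogenolysis cleaves the two benzyl ethers and the benzyl ester in one operation at a stage with no C=C bond, while the lactone, the silyl ether and all stereocentres are untouched.

**Step 11**
Reactants: 19 hydroxy acid
Product: 20 pentafluorophenyl ester of 19
Conditions: C6F5OH, DCC, EtOAc, 0 °C to rt
Reagents that add atoms: pentafluorophenol, Oc1c(F)c(F)c(F)c(F)c1F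
Why: Carbodiimide esterification without an acyl-transfer catalyst converts the acid into an active ester, and the tertiary and the hindered secondary hydroxyl should not be acylated under these conditions.

**Step 12**
Reactants: 20 pentafluorophenyl ester; 3 (E)-dodec-4-en-3-one
Product: 22 cage-fused 2,3-dihydro-4H-pyran-4-one (ring O on C4, ring carbonyl on C5; 3-methyl; 2-[(E)-non-1-enyl]), via diketone 21 (not isolated)
Conditions: MgBr2·OEt2, iPr2NEt, CH2Cl2, rt; aqueous work-up; crude with TsOH·H2O (10 mol%), CH2Cl2, rt
Reagents that add atoms: none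
Why: Soft enolisation of the enone at its ethyl CH2 and C-acylation by the active ester (Claisen-type acylation) should give the β-diketone, whose distal carbonyl is attacked by the neighbouring tertiary hydroxyl and dehydrated under acid to the six-membered vinylogous ester, as in chromone formation; the methyl-bearing carbon becomes sp2, so no stereocentre is created.

**Step 13**
Reactants: 22 cage-fused dihydropyranone
Product: 24 tert-butyldiphenylsilyl ether of the target, via allylic alcohol 23 (not isolated)
Conditions: NaBH4, CeCl3·7H2O, MeOH, −78 °C; work-up; crude with Et3SiH, TFA, CH2Cl2, −78 °C to −40 °C; Et3N quench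
Reagents that add atoms: none
Why: Luche 1,2-reduction gives the allylic alcohol, which ionises under acid to the cyclic allyl oxocarbenium ion (Ferrier-type reductive transposition; the ring holds the alkene s-cis to the C=O+ unit, so Nazarov closure is not possible), and triethylsilane should deliver hydride to pyran C2 on the face anti to the lactone carbonyl, which lies 1,3-diaxially under the other face, so the nonenyl group ends syn to the lactone bridge as in the target.

**Step 14**
Reactants: 24 silyl ether of the target
Product: 25 CNP0127096.1 (target)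
Conditions: Bu4NF, AcOH, THF, 0 °C to rt
Reagents that add atoms: none
Why: Fluoride cleaves the silyl ether, acetic acid buffering should keep the bridged lactone and the doubly allylic ether intact, and no stereocentre is touched.

**Compound list**

1 | octanal | CCCCCCCC=O | starting material
2 | diethyl (2-oxobutyl)phosphonate | CCC(=O)CP(=O)(OCC)OCC | starting material
3 | (E)-dodec-4-en-3-one | CCCCCCC/C=C/C(=O)CC | intermediate
4 | (S)-epibromohydrin | BrC[C@@H]1CO1 | starting material
5 | acetylene | C#C | starting material
6 | (S)-1-bromopent-4-yn-2-ol | BrC[C@@H](O)CC#C | intermediate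
7 | tert-butyl{[(2S)-1-bromopent-4-yn-2-yl]oxy}diphenylsilane | BrC[C@@H](O[Si](c1ccccc1)(c1ccccc1)C(C)(C)C)CC#C | intermediate
8 | tert-butyl 2-(benzyloxy)acetate | CC(C)(C)OC(=O)COCc1ccccc1 | starting material
9 | dibenzyl oxalate | O=C(OCc1ccccc1)C(=O)OCc1ccccc1 | starting material
10 | 1-benzyl 4-tert-butyl 3-(benzyloxy)-2-oxobutanedioate | CC(C)(C)OC(=O)C(OCc1ccccc1)C(=O)C(=O)OCc1ccccc1 | intermediate
11 | 1-benzyl 4-tert-butyl (2E)-3-(benzyloxy)-2-{[(trifluoromethyl)sulfonyl]oxy}but-2-enedioate (triflate cis to the tert-butyl ester) | CC(C)(C)OC(=O)/C(OCc1ccccc1)=C(OS(=O)(=O)C(F)(F)F)/C(=O)OCc1ccccc1 | intermediate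
12 | 1-benzyl 4-tert-butyl (2Z)-3-(benzyloxy)-2-[(4S)-5-bromo-4-(tert-butyldiphenylsilyloxy)pent-1-yn-1-yl]but-2-enedioate | CC(C)(C)OC(=O)/C(OCc1ccccc1)=C(C#CC[C@@H](CBr)O[Si](c1ccccc1)(c1ccccc1)C(C)(C)C)/C(=O)OCc1ccccc1 | intermediate
13 | enynoic acid (free carboxylic acid in place of the tert-butyl ester of 12) | OC(=O)/C(OCc1ccccc1)=C(C#CC[C@@H](CBr)O[Si](c1ccccc1)(c1ccccc1)C(C)(C)C)/C(=O)OCc1ccccc1 | intermediate (not isolated)
14 | benzyl 3-(benzyloxy)-6-[(2S)-3-bromo-2-(tert-butyldiphenylsilyloxy)propyl]-2-oxo-2H-pyran-4-carboxylate | O=C1OC(C[C@@H](CBr)O[Si](c2ccccc2)(c2ccccc2)C(C)(C)C)=CC(C(=O)OCc2ccccc2)=C1OCc1ccccc1 | intermediate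
15 | benzyl vinyl ether | C=COCc1ccccc1 | starting material
16 | benzyl 4,8-bis(benzyloxy)-1-[(2S)-3-bromo-2-(tert-butyldiphenylsilyloxy)propyl]-3-oxo-2-oxabicyclo[2.2.2]oct-5-ene-5-carboxylate, 8-OBn syn to the C5=C6 bridge | c1ccccc1CO[C@@]23C(=O)O[C@@](C[C@@H](CBr)O[Si](c4ccccc4)(c4ccccc4)C(C)(C)C)(C=C2C(=O)OCc5ccccc5)C[C@H]3OCc6ccccc6 | intermediate
17 | radical cyclisation product as a mixture of C5 ester epimers | c1ccccc1CO[C@@]23C(=O)O[C@]4(C[C@H](O[Si](c7ccccc7)(c7ccccc7)C(C)(C)C)C[C@H]4C2C(=O)OCc5ccccc5)C[C@H]3OCc6ccccc6 | intermediate (not isolated)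
18 | cyclopentane-fused cage ester: tricyclic lactone with ring C1–CH2–CH(OTBDPS)–CH2–C6, C6–CH2 bond and C5 benzyl ester syn to the lactone bridge, 4-OBn, 8-OBn | c1ccccc1CO[C@@]23C(=O)O[C@]4(C[C@H](O[Si](c7ccccc7)(c7ccccc7)C(C)(C)C)C[C@H]4[C@H]2C(=O)OCc5ccccc5)C[C@H]3OCc6ccccc6 | intermediate
19 | hydroxy acid: C5 carboxylic acid, C4 and C8 hydroxyls free | O[C@@]23C(=O)O[C@]4(C[C@H](O[Si](c7ccccc7)(c7ccccc7)C(C)(C)C)C[C@H]4[C@H]2C(=O)O)C[C@H]3O | intermediate
20 | pentafluorophenyl ester of 19 | O[C@@]23C(=O)O[C@]4(C[C@H](O[Si](c7ccccc7)(c7ccccc7)C(C)(C)C)C[C@H]4[C@H]2C(=O)Oc5c(F)c(F)c(F)c(F)c5F)C[C@H]3O | intermediate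
21 | β-diketone: C5 carries an (E)-2-methyl-3-oxododec-4-enoyl group (methyl-bearing carbon as epimers or enol) | O[C@@]23C(=O)O[C@]4(C[C@H](O[Si](c7ccccc7)(c7ccccc7)C(C)(C)C)C[C@H]4[C@H]2C(=O)C(C)C(=O)/C=C/CCCCCCC)C[C@H]3O | intermediate (not isolated)
22 | cage-fused 2,3-dihydro-4H-pyran-4-one: ring O on C4, ring carbonyl on C5, 3-methyl, 2-[(E)-non-1-enyl] | CCCCCCC/C=C/C1O[C@@]23C(=O)O[C@]4(C[C@H](O[Si](c7ccccc7)(c7ccccc7)C(C)(C)C)C[C@H]4[C@H]2C(=O)C=1C)C[C@H]3O | intermediate
23 | allylic alcohol from 22 (ring carbonyl reduced, carbinol epimers) | CCCCCCC/C=C/C1O[C@@]23C(=O)O[C@]4(C[C@H](O[Si](c7ccccc7)(c7ccccc7)C(C)(C)C)C[C@H]4[C@H]2C(O)C=1C)C[C@H]3O | intermediate (not isolated)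
24 | tert-butyldiphenylsilyl ether of the target (cyclopentanol oxygen silylated) | CCCCCCC/C=C/[C@H]1O[C@@]23C(=O)O[C@]4(C[C@H](O[Si](c7ccccc7)(c7ccccc7)C(C)(C)C)C[C@H]4[C@H]2C=C1C)C[C@H]3O | intermediate
25 | CNP0127096.1 | CCCCCCC/C=C/[C@H]1O[C@@]23C(=O)O[C@]4(C[C@H](O)C[C@H]4[C@H]2C=C1C)C[C@H]3O | target

**Count**

Total steps: 14. Longest linear sequence: 11 steps (steps 4 to 14; the alkyne branch, steps 2, 3 and 6 to 14, is equally long).

**Steps most likely to fail**

1. Step 8. The process at risk is facial and regiochemical control in the cycloaddition. Two-point binding of a 3-benzyloxy lactone to the copper catalyst is an untested substrate pattern, and an unselective approach of the enol ether would erode the absolute configuration of the whole cage. Fallback, auxiliary control instead of catalyst control: starting from 14, the cycloaddition is run with the enantiopure enol ether [1-(ethenyloxy)ethyl]benzene F1 (whichever enantiomer leads to the cage configuration drawn; from 1-phenylethanol and vinyl acetate with [Ir(cod)Cl]2 and Na2CO3) under ZnBr2 in CH2Cl2 at −40 °C, which should give the 8-(1-phenylethoxy) cycloadduct F2. Radical closure under the conditions of step 9 should give the ester-epimer mixture F3 and, after DBU, the tricyclic ester F4. Hydrogenolysis as in step 10 removes the 1-phenylethyl group together with the benzyl groups and returns to the route at 19.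

2. Step 13. The process at risk is facial selectivity of hydride transfer to the pyranyl cation: the stereoelectronically preferred pseudo-axial attack opposes the steric bias of the lactone carbonyl. Fallback, intramolecular delivery: starting from 22, the C8 hydroxyl is silylated with iPr2SiHCl and imidazole to give the hydrosilyl ether F5. Luche reduction should give the allylic alcohol F6. BF3·OEt2 at −78 °C ionises it, and the tethered Si–H, held on the pyran face that carries the C8 substituent, should transfer hydride to pyran C2 and leave the fluorosilyl ether F7. Bu4NF and AcOH as in step 14 then remove both silicon groups, and the route is rejoined at 25.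

3. Step 12. The process at risk is site selectivity of the acylation: γ-deprotonation of the enone to a dienolate, or acyl transfer to the free hydroxyls, would divert the active ester from the ethyl carbon. Fallback, reversed roles of the partners: starting from 20, acyl substitution with EtMgBr and CuBr·SMe2 in THF at −78 °C should give the ethyl ketone F8. Its enolisation with MgBr2·OEt2 and iPr2NEt, favoured on the ethyl side, and C-acylation with 1-[(E)-dec-2-enoyl]benzotriazole F9 (from (E)-dec-2-enoic acid, benzotriazole and SOCl2) should give the same diketone 21, which closes under the acid conditions of step 12, and the route is rejoined at 22.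

**Further compounds**

F1 | step 8 | [1-(ethenyloxy)ethyl]benzene (one enantiomer; the structures of F1–F4 do not show the hand of the 1-phenylethyl group) | C=COC(C)c1ccccc1
F2 | step 8 | cycloadduct as 16 with 8-(1-phenylethoxy) in place of 8-benzyloxy | c1ccccc1CO[C@@]23C(=O)O[C@@](C[C@@H](CBr)O[Si](c4ccccc4)(c4ccccc4)C(C)(C)C)(C=C2C(=O)OCc5ccccc5)C[C@H]3OC(C)c6ccccc6
F3 | step 8 | radical cyclisation product from F2 as a mixture of C5 ester epimers | c1ccccc1CO[C@@]23C(=O)O[C@]4(C[C@H](O[Si](c7ccccc7)(c7ccccc7)C(C)(C)C)C[C@H]4C2C(=O)OCc5ccccc5)C[C@H]3OC(C)c6ccccc6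
F4 | step 8 | tricyclic ester as 18 with 8-(1-phenylethoxy) in place of 8-benzyloxy | c1ccccc1CO[C@@]23C(=O)O[C@]4(C[C@H](O[Si](c7ccccc7)(c7ccccc7)C(C)(C)C)C[C@H]4[C@H]2C(=O)OCc5ccccc5)C[C@H]3OC(C)c6ccccc6
F5 | step 13 | C8 O-(diisopropylsilyl) ether of 22 | CCCCCCC/C=C/C1O[C@@]23C(=O)O[C@]4(C[C@H](O[Si](c7ccccc7)(c7ccccc7)C(C)(C)C)C[C@H]4[C@H]2C(=O)C=1C)C[C@H]3O[SiH](C(C)C)C(C)C
F6 | step 13 | allylic alcohol from F5 (carbinol epimers) | CCCCCCC/C=C/C1O[C@@]23C(=O)O[C@]4(C[C@H](O[Si](c7ccccc7)(c7ccccc7)C(C)(C)C)C[C@H]4[C@H]2C(O)C=1C)C[C@H]3O[SiH](C(C)C)C(C)C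
F7 | step 13 | C8 O-(fluorodiisopropylsilyl) ether of 24 | CCCCCCC/C=C/[C@H]1O[C@@]23C(=O)O[C@]4(C[C@H](O[Si](c7ccccc7)(c7ccccc7)C(C)(C)C)C[C@H]4[C@H]2C=C1C)C[C@H]3O[Si](F)(C(C)C)C(C)C
F8 | step 12 | ethyl ketone: propanoyl group on C5 in place of the active ester of 20 | O[C@@]23C(=O)O[C@]4(C[C@H](O[Si](c7ccccc7)(c7ccccc7)C(C)(C)C)C[C@H]4[C@H]2C(=O)CC)C[C@H]3O
F9 | step 12 | 1-[(E)-dec-2-enoyl]-1H-benzotriazole | CCCCCCC/C=C/C(=O)n1nnc2ccccc12
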